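All runs stem from a simulated flask on assumed constants; noise was put on by code.

Count the base. You suspect it runs short in these flasks, so before any number I give you a bound.

| setting | green | blue | amber | dawn | midnight | autumn |
|---|---|---|---|---|---|---|
| acidic substrate | 0.060 M | 0.060 M | 0.060 M | 0.060 M | 0.060 M (fed, over 2.5 h) | 0.060 M |
| free base | 0.078 M | 0.039 M | 0.16 M | 0.0780 M | 0.0780 M | 0.0780 M |
| electrophile | 0.18 M | 0.18 M | 0.18 M | 0.180 M | 0.180 M | 0.180 M (fed, over 2.5 h) |
| remark | run made earlier | run made earlier | run made earlier | everything together at the start | all else is in the flask from the start; the feed brings no volume worth counting | all else is in the flask from the start; the feed brings no volume worth counting |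
| time |  |  |  | 6.0 h | 6.0 h | 6.0 h |

| run | time / h | target / % |
|---|---|---|
| green | 0.417 | 33.6 |
| green | 1.33 | 55.5 |
| green | 2.50 | 67.1 |
| green | 4.00 | 74.2 |
| blue | 0.833 | 33.1 |
| blue | 2.00 | 44.8 |
| blue | 2.50 | 47.5 |
| blue | 4.00 | 51.5 |
| amber | 0.250 | 33.4 |
| amber | 0.667 | 56.6 |
| amber | 1.50 | 74.2 |
| amber | 4.00 | 88.5 |

(scatter of a reading: 0.5 percentage points)

- steps that have been proposed: acidic substrate + free base <-> protonated base + anion; anion -> side product; electrophile + anion -> target

1. the flask with the highest amount of target, in percent of the acidic substrate charged ("all alike" if they lie within 1.5 percentage points) (dawn / midnight / autumn / all alike)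
2. final target, as a percentage of the acidic substrate charged, in dawn
3. final target, as a percentage of the acidic substrate charged, in midnight
4. final target, as a percentage of the acidic substrate charged, in autumn

The proposed steps are these: acidic substrate hands its proton to free base, giving protonated base and anion, and anion then goes on to target with electrophile, or to side product. Each molecule of anion, target or side product therefore stands for one free base turned into protonated base. Dawn, midnight and autumn share the ratio 130 % of c(free base) to c(acidic substrate) as charged, which I call the base cover. Think of it as tank size. Target plus side product, in percent of the acidic substrate charged, stays below the smaller of 100% and the cover.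

In blue the cover is 65.0 %, so free base is the limiting reagent there, and its last reading of 51.5 % lies under that ceiling. In dawn, midnight and autumn the cover is above 100%, so acidic substrate is the limiting reagent and, by this count, free base does not run short: the ceiling is 100%. I commit to this much for dawn, which has green's charges: at 6.0 h it stands above green's last reading of 74.2 % and below that ceiling.

The forecast gives 79.5 % for dawn, 76 % for midnight and 75.5 % for autumn, and puts dawn first, saying: “Dawn extrapolates from green”.

The flask gives 79.8 % in dawn, 76.0 % in midnight and 71.0 % in autumn, so dawn is highest. At 6.00 h dawn still holds 15.2 % of its acidic substrate. The cover puts free base at 23.1 % of its own charge once the substrate has reacted, and dawn left until 60.0 h stands at 23.2 %, with 0.110 % of acidic substrate.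

    acidic substrate + free base ⇌ protonated base + anion, settled at all times (K = 0.0440)
    anion → side product (k = 1.18 × 10⁻⁴ s⁻¹)
    electrophile + anion → target (k = 0.0130 M⁻¹ s⁻¹)

Take autumn with 0.24 M of acidic substrate: the cover falls to 32.5 %, so free base becomes the limiting reagent and that is the ceiling. The computed flask gives 26.7 % target and 4.80 % side product, together 31.5 %, with 68 % of acidic substrate left.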